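| flask | substrate | solid partner | remark | time |
|---|---|---|---|---|
| alpha | 0.0020 M | 1.2 equiv | the very flask that is asked about, followed so far |  |
| flask | 0.0020 M | 1.20 equiv |  | 30 min |

alpha run (percent of the substrate charged)

| time / min | target / % |
|---|---|
| 6.00 | 14.5 |
| 12.0 | 21.7 |
| 20.0 | 23.3 |
| 25.0 | 20.7 |
| 30.0 | 21.1 |

(standard deviation of a reading: 0.5 percentage points)

- north-west: change nothing and wait 1.0 h more
- south-west: at 30 min add substrate, 50.0% of the amount charged, then wait 1.0 h
- west: at 30 min take out 90% of the target then present, then wait 1.0 h

- as a solid, counted per litre of solution: solid partner
- removed target is counted in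
- at the start none of the solid partner is in solution
- additions bring no volume worth counting

* target, in percent of the substrate first charged, at 30 min
* which option adds most target ("none" when 2 percentage points or less is all one gets) (north-west / south-west / west / none)
* target present, with what was taken out counted in, in percent of the substrate first charged, after north-west
* target present, with what was taken out counted in, in percent of the substrate first charged, after west

A first-order fall keeps one thing unchanged: the share of target that survives a given wait, whatever amount stands there. So we fold the alpha run and the wait into one number. We replace the late curve by its mean slope: from 20.0 min to 30.0 min the logarithm of the target readings falls at 0.00992 min⁻¹, and over 1.0 h that gives 0.595. This is the loss number N, the mean rate of fall times the wait, and its scatter is about 0.201. In words, we expect a share e^(−N) = 0.552 of the target to survive the hour.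

The mean line stands at 20.6% at 30 min, our figure for now. We reckon 11.4% after north-west and 19.7% after west. For south-west we give the added substrate the yield read at 20.0 min, which makes 17.8%. Was one number enough? With N lower by its scatter, south-west reaches 21.8%, still within 2 percentage points of now, so we say none.

The forecast differs: now 21.7%, best west, 21.7% after north-west and 36.5% after west, since its “simplest reading is a reversible equilibrium”.

The flask gives now 19.9%, best none, 4.83% after north-west and 18.6% after west.

    substrate → intermediate (k = 0.00669 s⁻¹)
    fresh partner + intermediate → target (k = 13.4 L mol⁻¹ s⁻¹)
    2 intermediate → homo product (k = 3.50 L mol⁻¹ s⁻¹)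
    fresh partner + target → over-reaction product (k = 2.62 L mol⁻¹ s⁻¹)
    solid partner ⇌ fresh partner, rate k5*(cs5 - [fresh partner]) while solid is left; crystals form when [fresh partner] > cs5 (solubility = 0.160 mM, k = 0.0198 s⁻¹)
    fresh partner → decomposition product (k = 3.91 × 10⁻⁶ s⁻¹)

Taken from the flask's 19.9% at 30 min and 4.83% after north-west, N is 1.42, against the 0.595 we read off the alpha run. At 30 min in the flask, target is made at 0.210 of the rate at which it is used up, each step taken net, so more slowly than it goes. Meanwhile in the flask c(fresh partner) goes from 1.50 × 10⁻⁴ M at 30.0 min to 1.59 × 10⁻⁴ M at 120 min, which suits a pseudo-first-order fall of the target. The neighbouring flask, left until 2.0 h, waits 90.0 min after 30 min; N stretched to that wait gives 2.36%, and that flask holds 2.29%.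

The numbers in the tables stem from a simulated flask on assumed constants, noise included.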